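The depside is cut at its aryl ester into a ring-B acid, made from atraric acid, and a ring-A phenol. Everything rests on ring A (C1 CO2Me, C2 OMe, C3 Me, C4 O-acyl, C5 Me, C6 Me). C6 bears a methyl group, the adjacent C1 bears the ester carbon, and the C2 methoxy oxygen flanks C1. This is the array produced when a carbon nucleophile and then a carbon electrophile add across a 3-methoxyaryne. In one pot the key step converts a pentasubstituted bromide into the hexasubstituted benzoate, forging both C–C bonds under regiocontrol by the C2 oxygen. Its precursor is 1-bromo-3,5-dimethoxy-2,4-dimethylbenzene, whose only ring hydrogen lies between Br and OMe.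

Key step: step 3

Remark on the chemistry: lithium amides deprotonate bromoarenes preferentially beside bromine, so the methyl group between the two oxygens is not introduced by metalation but bought as the formyl carbon of aldehyde 1; the two ring hydrogens of 2 are then equivalent, the single metalation before the key step is unambiguous, and to keep this symmetry both ring-A oxygens stay methyl ethers until step 4.
Numbering: ring A is unprimed as above; ring B is primed (C1' acyl, C2' OMe, C3' Me, C4' OH, C5' Cl, C6' Me); ring-B building blocks use the same locants unprimed; the target has no stereocentre.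

Step 1
Reactants: 1 4-bromo-2,6-dimethoxybenzaldehyde
Product: 2 5-bromo-1,3-dimethoxy-2-methylbenzene
Conditions: Et3SiH (3 equiv), TFA, CH2Cl2, 0 °C to rt
Reagents that add atoms: none
Why: Ionic hydrogenation (silane/acid deoxygenation) suits electron-rich benzaldehydes because the 2,6-dimethoxybenzyl cation forms easily and is captured by hydride, the C–Br bond is inert, and the future C3 methyl group is fixed between the two oxygens without any regiochemical question.

Step 2
Reactants: 2 5-bromo-1,3-dimethoxy-2-methylbenzene; 3 iodomethane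
Product: 5 1-bromo-3,5-dimethoxy-2,4-dimethylbenzene, via aryllithium 4 (not isolated)
Conditions: lithium 2,2,6,6-tetramethylpiperidide (LiTMP, from TMPH + n-BuLi, 1.05 equiv), THF, −78 °C; MeI, −78 °C to rt
Reagents that add atoms: iodomethane (3), CI
Why: In this deprotonative ortho-lithiation each of the two equivalent ring hydrogens of 2 is flanked by Br and OMe and is the most acidic site, aryllithium 4 keeps its bromide at −78 °C, and SN2 methylation by MeI is fast at that temperature.

Step 3
Reactants: 5 1-bromo-3,5-dimethoxy-2,4-dimethylbenzene; 6 methylmagnesium bromide; 7 methyl chloroformate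
Product: 11 methyl 2,4-dimethoxy-3,5,6-trimethylbenzoate, via aryllithium 8 (not isolated), via aryne 9 (not isolated), via arylmagnesium bromide 10 (not isolated)
Conditions: lithium 2,2,6,6-tetramethylpiperidide (LiTMP, from TMPH + n-BuLi, 1.2 equiv), THF, −78 °C; MeMgBr (4 equiv), −78 °C to rt; ClCO2Me (excess over all organometal), −20 °C to rt
Reagents that add atoms: methylmagnesium bromide (6), C[Mg]Br; methyl chloroformate (7), COC(=O)Cl
Why: LiTMP removes the single ring hydrogen of 5, acidified by the flanking Br and OMe, and aryllithium 8 loses LiBr on warming, with MeMgBr already present, to give aryne 9 across the future C1 and C6. MeMgBr carbometalates 9 at the aryne carbon remote from the methoxy group, because the inductively withdrawing oxygen distorts the triple bond and stabilises and chelates the metal-bearing carbon next to it, so CH3 ends on C6 and magnesium on C1 (10). Methyl chloroformate then acylates 10, and the doubly ortho-substituted ester 11 is too shielded to take up a second organometal. The closest known reaction type is the three-component coupling of 3-alkoxyarynes with Grignard reagents and carbon electrophiles. No ring is closed and no stereocentre is formed. The selectivity needed is regiochemical (methyl to C6, not C1), and it rests on the electronic bias of the C2 methoxy group outweighing the small steric penalty that the C5 methyl group imposes on the slim methyl nucleophile.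

Step 4
Reactants: 11 methyl 2,4-dimethoxy-3,5,6-trimethylbenzoate
Product: 12 methyl 2,4-dihydroxy-3,5,6-trimethylbenzoate
Conditions: BBr3 (3 equiv), CH2Cl2, −78 °C to rt; H2O
Reagents that add atoms: none
Why: In this Lewis-acid ether cleavage BBr3 binds both twisted, doubly flanked methoxy oxygens (the one at C2 helped by chelation to the ester carbonyl) and bromide removes the methyl groups by SN2, while the shielded methyl ester reacts far more slowly at or below room temperature.

Step 5
Reactants: 13 atraric acid (methyl 2,4-dihydroxy-3,6-dimethylbenzoate)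
Product: 14 methyl 5-chloro-2,4-dihydroxy-3,6-dimethylbenzoate
Conditions: SO2Cl2 (1.05 equiv), CH2Cl2, 0 °C to rt
Reagents that add atoms: sulfuryl chloride, O=S(=O)(Cl)Cl
Why: In this electrophilic aromatic chlorination C5 is the only unsubstituted ring carbon of 13 and lies ortho to the C4 hydroxyl and para to the C2 hydroxyl, so one equivalent of reagent can only give the 5-chloro compound.

Step 6
Reactants: 14 methyl 5-chloro-2,4-dihydroxy-3,6-dimethylbenzoate; 15 benzyl bromide
Product: 16 methyl 4-(benzyloxy)-5-chloro-2-hydroxy-3,6-dimethylbenzoate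
Conditions: BnBr (1.05 equiv), K2CO3, acetone, reflux
Reagents that add atoms: benzyl bromide (15), BrCc1ccccc1
Why: In this Williamson etherification the C2 hydroxyl is locked in a hydrogen bond to the ester carbonyl, so K2CO3 ionises and BnBr alkylates only the more acidic C4 hydroxyl.

Step 7
Reactants: 16 methyl 4-(benzyloxy)-5-chloro-2-hydroxy-3,6-dimethylbenzoate; 3 iodomethane
Product: 17 methyl 4-(benzyloxy)-5-chloro-2-methoxy-3,6-dimethylbenzoate
Conditions: MeI (excess), K2CO3, DMF, 50 °C
Reagents that add atoms: iodomethane (3), CI
Why: Williamson etherification in a polar aprotic solvent with excess MeI overcomes the chelation of the remaining phenol, and no other site of 16 can be alkylated.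

Step 8
Reactants: 17 methyl 4-(benzyloxy)-5-chloro-2-methoxy-3,6-dimethylbenzoate
Product: 18 4-(benzyloxy)-5-chloro-2-methoxy-3,6-dimethylbenzoic acid
Conditions: KOH, DMSO–H2O, 100 °C; aq HCl
Reagents that add atoms: potassium hydroxide, [K+].[OH-]
Why: Saponification of a doubly ortho-substituted benzoate needs poorly solvated hydroxide in hot aqueous DMSO, and the benzyl ether, the methyl ether and the unactivated aryl chloride tolerate these conditions.

Step 9
Reactants: 18 4-(benzyloxy)-5-chloro-2-methoxy-3,6-dimethylbenzoic acid; 12 methyl 2,4-dihydroxy-3,5,6-trimethylbenzoate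
Product: 20 methyl 4-{[4-(benzyloxy)-5-chloro-2-methoxy-3,6-dimethylbenzoyl]oxy}-2-hydroxy-3,5,6-trimethylbenzoate, via mixed anhydride 19 (not isolated)
Conditions: (CF3CO)2O, toluene, rt
Reagents that add atoms: none
Why: In this mixed-anhydride esterification of a hindered acid the electron-rich 2,6-disubstituted acid 18 ionises through 19 to an acylium ion whose linear carbonyl carbon escapes the ortho shielding, and of the two phenols of 12 only O4–H is free of the hydrogen bond to the ester carbonyl.

Step 10
Reactants: 20 methyl 4-{[4-(benzyloxy)-5-chloro-2-methoxy-3,6-dimethylbenzoyl]oxy}-2-hydroxy-3,5,6-trimethylbenzoate; 3 iodomethane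
Product: 21 methyl 4-{[4-(benzyloxy)-5-chloro-2-methoxy-3,6-dimethylbenzoyl]oxy}-2-methoxy-3,5,6-trimethylbenzoate
Conditions: MeI (excess), K2CO3, DMF, 40 °C
Reagents that add atoms: iodomethane (3), CI
Why: This is the Williamson etherification of a chelated phenol as in step 7, and the depside carbonyl, shielded by four ortho substituents, meets no nucleophile in anhydrous carbonate that could cleave it.

Step 11
Reactants: 21 methyl 4-{[4-(benzyloxy)-5-chloro-2-methoxy-3,6-dimethylbenzoyl]oxy}-2-methoxy-3,5,6-trimethylbenzoate
Product: 22 methyl 4-[(5-chloro-4-hydroxy-2-methoxy-3,6-dimethylbenzoyl)oxy]-2-methoxy-3,5,6-trimethylbenzoate (CNP0192286.0)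
Conditions: H2 (1 atm), Pd/C, EtOAc, rt, no base
Reagents that add atoms: none
Why: Catalytic hydrogenolysis of the benzyl aryl ether should be much faster than reduction of an electron-rich aryl chloride when no base is present, and both esters and both methyl ethers are inert.

Compound list
1 | 4-bromo-2,6-dimethoxybenzaldehyde | COc1cc(Br)cc(OC)c1C=O | starting material
2 | 5-bromo-1,3-dimethoxy-2-methylbenzene | COc1cc(Br)cc(OC)c1C | intermediate
3 | iodomethane | CI | starting material
4 | (6-bromo-2,4-dimethoxy-3-methylphenyl)lithium | [Li]c1c(Br)cc(OC)c(C)c1OC | intermediate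
5 | 1-bromo-3,5-dimethoxy-2,4-dimethylbenzene | COc1cc(Br)c(C)c(OC)c1C | intermediate
6 | methylmagnesium bromide | C[Mg]Br | starting material
7 | methyl chloroformate | COC(=O)Cl | starting material
8 | (2-bromo-4,6-dimethoxy-3,5-dimethylphenyl)lithium | [Li]c1c(Br)c(C)c(OC)c(C)c1OC | intermediate
9 | 1,2-didehydro-3,5-dimethoxy-4,6-dimethylbenzene (aryne) | COC1=C(C)C(OC)=C(C)C#C1 | intermediate
10 | (2,4-dimethoxy-3,5,6-trimethylphenyl)magnesium bromide | COc1c([Mg]Br)c(C)c(C)c(OC)c1C | intermediate
11 | methyl 2,4-dimethoxy-3,5,6-trimethylbenzoate | COC(=O)c1c(C)c(C)c(OC)c(C)c1OC | intermediate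
12 | methyl 2,4-dihydroxy-3,5,6-trimethylbenzoate | COC(=O)c1c(C)c(C)c(O)c(C)c1O | intermediate
13 | atraric acid (methyl 2,4-dihydroxy-3,6-dimethylbenzoate) | COC(=O)c1c(C)cc(O)c(C)c1O | starting material
14 | methyl 5-chloro-2,4-dihydroxy-3,6-dimethylbenzoate | COC(=O)c1c(C)c(Cl)c(O)c(C)c1O | intermediate
15 | benzyl bromide | BrCc1ccccc1 | starting material
16 | methyl 4-(benzyloxy)-5-chloro-2-hydroxy-3,6-dimethylbenzoate | COC(=O)c1c(C)c(Cl)c(OCc2ccccc2)c(C)c1O | intermediate
17 | methyl 4-(benzyloxy)-5-chloro-2-methoxy-3,6-dimethylbenzoate | COC(=O)c1c(C)c(Cl)c(OCc2ccccc2)c(C)c1OC | intermediate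
18 | 4-(benzyloxy)-5-chloro-2-methoxy-3,6-dimethylbenzoic acid | OC(=O)c1c(C)c(Cl)c(OCc2ccccc2)c(C)c1OC | intermediate
19 | 4-(benzyloxy)-5-chloro-2-methoxy-3,6-dimethylbenzoic trifluoroacetic anhydride | FC(F)(F)C(=O)OC(=O)c1c(C)c(Cl)c(OCc2ccccc2)c(C)c1OC | intermediate
20 | methyl 4-{[4-(benzyloxy)-5-chloro-2-methoxy-3,6-dimethylbenzoyl]oxy}-2-hydroxy-3,5,6-trimethylbenzoate | COC(=O)c1c(C)c(C)c(OC(=O)c2c(C)c(Cl)c(OCc3ccccc3)c(C)c2OC)c(C)c1O | intermediate
21 | methyl 4-{[4-(benzyloxy)-5-chloro-2-methoxy-3,6-dimethylbenzoyl]oxy}-2-methoxy-3,5,6-trimethylbenzoate | COC(=O)c1c(C)c(C)c(OC(=O)c2c(C)c(Cl)c(OCc3ccccc3)c(C)c2OC)c(C)c1OC | intermediate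
22 | methyl 4-[(5-chloro-4-hydroxy-2-methoxy-3,6-dimethylbenzoyl)oxy]-2-methoxy-3,5,6-trimethylbenzoate | COC(=O)c1c(C)c(C)c(OC(=O)c2c(C)c(Cl)c(O)c(C)c2OC)c(C)c1OC | target

Total step count: 11
Longest linear sequence: 7 (steps 1–4 and 9–11; the ring-B branch, steps 5–8 and 9–11, is equally long)

Steps most likely to fail

1. Step 3.
- What may go wrong: carbometalation by MeMgBr may be slow, so that the aryne is consumed by aryllithium 8 or by the amine. Proton transfer may also quench the arylmagnesium before acylation. Attack at the wrong aryne terminus is the lesser danger.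
- Fallback (from 5, back at 11): the two C–C bonds are made one after the other on the intact ring instead of across an aryne. Negishi coupling of 5 with MeZnCl (Pd(PPh3)4, THF, 60 °C) should give 1,3-dimethoxy-2,4,5-trimethylbenzene F1. NBS in MeCN should brominate its single ring C–H, which is ortho to one methoxy group and para to the other, to give 1-bromo-2,4-dimethoxy-3,5,6-trimethylbenzene F2. Bromine–lithium exchange with n-BuLi (THF, −78 °C) gives (2,4-dimethoxy-3,5,6-trimethylphenyl)lithium F3, which is acylated with methyl chloroformate 7 to rejoin the route at 11.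

2. Step 9.
- What may go wrong: acyl transfer between two doubly ortho-flanked partners may be sluggish, acylation may also occur at O2, or acid may strip the benzyl group.
- Fallback (from 12 and 18, back at 21): a single phenol is offered, and the acid-mediated transfer is replaced by an acyl chloride/phenoxide union.
 - 12 is benzylated at O4 (benzyl bromide 15, K2CO3, acetone) to methyl 4-(benzyloxy)-2-hydroxy-3,5,6-trimethylbenzoate F4.
 - F4 is methylated at O2 (iodomethane 3, K2CO3, DMF) to methyl 4-(benzyloxy)-2-methoxy-3,5,6-trimethylbenzoate F5.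
 - F5 is hydrogenolysed (H2, Pd/C, EtOAc) to methyl 4-hydroxy-2-methoxy-3,5,6-trimethylbenzoate F6.
 - NaH in THF converts F6 into sodium 3-methoxy-4-(methoxycarbonyl)-2,5,6-trimethylphenolate F7.
 - (COCl)2 with catalytic DMF converts 18 into 4-(benzyloxy)-5-chloro-2-methoxy-3,6-dimethylbenzoyl chloride F8.
 - F7 and F8 combine in THF at reflux to give 21 directly, so that step 10 falls away.

3. Step 2.
- What may go wrong: metalation of the electron-rich ring may be incomplete, the lithiated intermediate may lose LiBr prematurely, or a second metalation–methylation may occur at the last ring hydrogen.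
- Fallback (from 2, back at 5): the carbon is introduced by electrophilic substitution instead of through a carbanion beside bromine. Rieche formylation of 2 (Cl2CHOMe, TiCl4, CH2Cl2, 0 °C) can only strike one of the two equivalent positions ortho and para to the methoxy groups and should give 6-bromo-2,4-dimethoxy-3-methylbenzaldehyde F9. The ionic hydrogenation of step 1 (Et3SiH, TFA, CH2Cl2) then reduces F9 to 5.

Further compounds
F1 | step 3 | 1,3-dimethoxy-2,4,5-trimethylbenzene | COc1cc(C)c(C)c(OC)c1C
F2 | step 3 | 1-bromo-2,4-dimethoxy-3,5,6-trimethylbenzene | COc1c(Br)c(C)c(C)c(OC)c1C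
F3 | step 3 | (2,4-dimethoxy-3,5,6-trimethylphenyl)lithium | [Li]c1c(C)c(C)c(OC)c(C)c1OC
F4 | step 9 | methyl 4-(benzyloxy)-2-hydroxy-3,5,6-trimethylbenzoate | COC(=O)c1c(C)c(C)c(OCc2ccccc2)c(C)c1O
F5 | step 9 | methyl 4-(benzyloxy)-2-methoxy-3,5,6-trimethylbenzoate | COC(=O)c1c(C)c(C)c(OCc2ccccc2)c(C)c1OC
F6 | step 9 | methyl 4-hydroxy-2-methoxy-3,5,6-trimethylbenzoate | COC(=O)c1c(C)c(C)c(O)c(C)c1OC
F7 | step 9 | sodium 3-methoxy-4-(methoxycarbonyl)-2,5,6-trimethylphenolate | COC(=O)c1c(C)c(C)c([O-])c(C)c1OC.[Na+]
F8 | step 9 | 4-(benzyloxy)-5-chloro-2-methoxy-3,6-dimethylbenzoyl chloride | COc1c(C)c(OCc2ccccc2)c(Cl)c(C)c1C(Cl)=O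
F9 | step 2 | 6-bromo-2,4-dimethoxy-3-methylbenzaldehyde | COc1cc(Br)c(C=O)c(OC)c1C
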